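Atom labels used throughout: O1–C2–C3–O4 are the dioxane atoms, C9 is the CH2 on C3, ring A is the benzo ring of the benzodioxane, ring C is the catechol ring on C2, and "the biaryl" is the magnolol unit.

## Structural features

The target is a trilignan built on a 2,3-trans-disubstituted 1,4-benzodioxane. Its benzo ring (ring A) is the catechol ring of obovatol, carrying an allyl group and a 4-allylphenoxy group next to O4. C2 bears ring C, a 3-(4-allylphenoxy)-4,5-dihydroxyphenyl group, and is bonded to O1, the ring A oxygen remote from the aryloxy group. C3 is bonded to O4, the ring A oxygen flanked by the aryloxy group, and carries C9H2, which is linked through oxygen to one phenol of magnolol; the second biaryl phenol is free. C2 and C3 are the only stereocentres; they are adjacent, both R, with the ring C aryl group and the CH2O group trans. The fragile groups are five allyl groups (no hydrogenation, no alkene-isomerising bases or metals, no electrophilic oxidants), a free catechol and a free phenol, and the C2–O1 bond, a benzylic aryl ether para to oxygen that can re-ionise in acid or open to a quinone methide in base. The skeleton itself falls apart into two obovatol-type units and magnolol; the real difficulty is three selectivities at once: which of the two similar catechol oxygens of ring A goes to C2 and which to C3, the absolute configuration of two contiguous oxygenated carbons, and achieving both without touching the allyl groups. The key step exploits the linear chain C9–C3–C2–aryl: each carbon carries one heteroatom or aryl substituent, so the chain can be grown one carbon at a time on boron, C3 and then C2 each passing through an α-chloro boronate whose chloride is displaced with inversion.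

## Logic of the disconnections

**23 to 21.** The C2–O1 bond of the dioxane is cut, together with the three acid-labile masks. C2 is benzylic and para to a ring C oxygen, so the bond can be made by ionising a carbinol and letting O1 capture the cation. Ring closure and all deprotections collapse into one acid treatment of an acyclic chain. The demand is that the closure be trans. It must be steered by the fixed centre at C3, because the C2 configuration of 21 is lost in the cation, and the acid must spare five allyl groups.

**21 to 20.** The C2–O bond is traced back to a C2–B bond. This puts the chain into the boronic ester manifold, where carbon chains are extended stereospecifically. The forward step must oxidise boron with retention using a reagent that ignores terminal alkenes.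

**20 to 11 and 16.** The C2–C3 and C2–aryl bonds are cut, C2 becoming a one-carbon dichloromethyl carbenoid unit. This is the most simplifying cut: it separates ring C (16) from the ring A/biaryl half (11) and makes C2 from a boron-bound carbon. The forward step needs the chiral diol to choose which chloride leaves, the C3 carbon and then the aryl group to migrate in preference to β-elimination of an aryloxy group, and C3 to stay untouched.

**16 to 15, then 13 and 14, then 12.** The C–Mg bond, the diaryl ether C–O bond and the ketal are cut in turn. Symmetric 12 needs no regiocontrol in ketal formation, and the ketal leaves exactly one hydroxyl for arylation. The ether must be formed under conditions that leave the aryl bromide and the allyl group alone.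

**11 to 8 and 10.** The C3–O4 bond is cut. An α-chloro boronate is a strongly activated electrophile, and displacement with inversion converts the configuration chosen by the diol into that needed at C3. The nucleophile is a 2,6-disubstituted phenoxide, and O4 must be the only free oxygen of ring A. An unprotected catechol is not used: it would bind boron and is expected to react through its less hindered oxygen O1, which would put ring A on the chain the wrong way round.

**10 to 9.** The O1 protecting group is removed in thought. This places the regiochemical decision on ring A in a simple, early step where isomers can be separated and assigned. The demand is selective mono-protection of O1.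

**8 to 6.** The C3–C9 bond is cut. C3 is again a one-carbon carbenoid unit inserted into a C–B bond, leaving an achiral aryloxymethyl boronate. The diol alone must control the new centre.

**6 to 2 and 5; 5 to 3 and 4; 2 to 1.** The C9–O bond is cut (a phenoxide on a bromomethyl boronate), then the boronic ester (transesterification), then one MOM group. These cuts reach four purchasable compounds; the only demand is mono-protection of the symmetric bisphenol 1.

## Other disconnections considered

**Alternative 1:** one-carbon ring expansion of a benzylidene-type acetal.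
- **Cut:** C2–C3 and C3–O4. Rings A and C are first joined in the 2-aryl-1,3-benzodioxole A1, whose acetal carbon (the future C2) already carries ring C and both oxygens of 9. C3 and the ester carbon come from ethyl diazoacetate A2.
- **Forward key step:** a chiral Lewis acid would ionise the C2–O4 bond of A1 to an O1-oxocarbenium ion, A2 would add through carbon to C2, and the metal-bound O4 phenoxide would displace N2 from C3, closing the dioxane as the trans ester A3 ((2R,3S) by CIP, spatially as in 23).
- **In favour:** the complete benzodioxane with both stereocentres would arise in one step from an acetal close to 9. No boronic ester with a β-aryloxy leaving group is ever present. The ring is not closed through a C2 cation beside a finished C3 centre.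
- **Against:** the regiochemistry depends on which acetal C–O bond ionises. This is the same O1/O4 discrimination the chosen plan faces, but here the catalyst must achieve it inside the key step and not in a separable protection. The enantio-determining event is attack on a planar, freely rotating oxocarbenium ion held to the chiral metal only through a distant phenoxide. The diazonium intermediate has other exits (1,2-aryl or hydride shifts). A3 has an epimerisable C3–H and still needs ester reduction, Mitsunobu etherification with 2 and desilylation.
- **Comparison:** on step economy alternative 1 is the better plan (about seven operations against twelve). On convergence and building blocks it is the equal. On mechanism the chosen plan is safer, because each stereocentre is set in a separate stereospecific 1,2-shift of predictable sense, whereas the ring expansion would have to be developed as an enantioselective reaction on the real substrate.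

**Alternative 2:** ortho-quinone/cinnamyl ether hetero-Diels–Alder annulation.
- **Cut:** both C–O bonds of the dioxane, C3–O4 and C2–O1.
- **Forward key step:** ortho-quinone A4 (the oxidation product of 9) would act as the O=C–C=O heterodiene and add across the E double bond of cinnamyl biaryl ether A5 under a chiral Lewis acid to give A6, the tris-MOM ether of 23.
- **In favour:** this is the most convergent analysis; only an acid deprotection separates A6 from 23. The trans relationship follows stereospecifically from the E alkene by suprafacial addition. On this point the alternative is better than the chosen plan, where C2 is finally set by a substrate-controlled cation closure. No organometallic reagent meets the allyl groups.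
- **Against:** the regiochemistry (O4 to C3 and O1 to C2, not the reverse) rests on a small electronic difference between the two carbonyl groups of A4. A4 can also react as a carbodiene, dimerise, or oxidise its electron-rich partner. Enantiofacial control of an unfunctionalised styrene-type dienophile by a Lewis acid bound to the quinone is a hard requirement. Any error appears directly in the final skeleton, with no intermediate at which isomers could be removed.
- **Comparison:** better on step economy (about eight operations) and equal on building blocks. It is mechanistically less secure than the chosen plan, which fixes the regiochemistry in an early checkable step and the configuration through a chiral diol of known directing sense.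

**Alternative 3:** epoxide relay closing the dioxane at C3.
- **Cut:** C3–O4 last, C2–O1 earlier.
- **Forward key step:** K2CO3 in methanol would convert the C3-hydroxy C9-tosylate A7 (O1 already on C2, O4–H free) into the terminal epoxide A8. The neighbouring O4 phenoxide would open it at C3 in a 6-exo mode with inversion, giving the benzodioxane-3-methanol A9.
- **In favour:** A7 would come from a Sharpless epoxidation, a benzylic epoxide opening and a sulfonylation on the ring C side, so both centres enter the ring by stereospecific steps; at C2 this is better than the chosen plan. The first C–O bond made is C2–O1, which uses the less hindered oxygen of 9, so the intrinsic reactivity of ring A works for this plan (also better). No hindered phenoxide has to attack a boron-bearing carbon.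
- **Against:** the whole enantiomeric purity hangs on an SN2 opening of an electron-rich aryl epoxide at its benzylic carbon by a phenol, where partial ionisation would erode C2. The sulfonylation must select the primary hydroxyl beside a free phenol. A9 still needs Mitsunobu etherification with 2 and the same acid deprotection, in which the C2–O1 bond can re-ionise as in the chosen route.
- **Comparison:** equal in length (about twelve operations) and more conventional in its reactions. The chosen plan is preferred because its weak points are expected to cost yield (elimination from borates), whereas the weak point of alternative 3 sits at a stereodefining C–O bond.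

Key step: step 10

**Assumptions and remarks on the chemistry**

- Diisopropyl (bromomethyl)boronate 4 and (4-allylphenyl)boronic acid 14 are taken as purchasable reagents.
- The usual sense of the Matteson homologation with C2-symmetric diols, (S,S)-diol ester giving the (R)-α-chloro boronate when the ranking is Cl > migrated carbon > B, is taken to hold for these oxygenated chains.
- C3 is not touched after step 6. Its descriptor still changes (S in 11, R in 18, S in 20, R in 21 to 23) only because the ranking of its neighbours changes.

**Abbreviations in names**

- ArA = 4-allyl-2-(4-allylphenoxy)-6-(methoxymethoxy)phenyl (ring A, bonded through O4).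
- BiAr = 5,5'-diallyl-2'-(methoxymethoxy)biphenyl-2-yl (magnolol unit).
- ArC = 7-(4-allylphenoxy)-2,2-dimethyl-1,3-benzodioxol-5-yl (ring C as acetonide).

## Steps

Step 1
Reactants: 1 magnolol
Product: 2 mono-MOM magnolol (5,5'-diallyl-2'-(methoxymethoxy)biphenyl-2-ol)
Conditions: MOMCl (1.0 equiv), iPr2NEt, CH2Cl2, 0 °C → rt
Reagents that add atoms: chloromethyl methyl ether (MOMCl), COCCl
Why: O-alkylation of one phenol of the C2-symmetric bisphenol (Williamson-type acetal ether formation); with one equivalent of MOMCl the mono-ether should predominate, and recovered 1 and bis-ether can be separated and recycled.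

Step 2
Reactants: 3 (S,S)-1,2-dicyclohexylethane-1,2-diol; 4 diisopropyl (bromomethyl)boronate
Product: 5 (4S,5S)-2-(bromomethyl)-4,5-dicyclohexyl-1,3,2-dioxaborolane
Conditions: Et2O, rt; evaporation of volatiles
Reagents that add atoms: none
Why: Transesterification of the acyclic boronic ester by the 1,2-diol, driven by the chelate effect and by removal of volatile 2-propanol; no stereocentre is touched.

Step 3
Reactants: 2 mono-MOM magnolol; 5 bromomethyl boronate
Product: 6 (4S,5S)-2-[(BiAr-oxy)methyl]-4,5-dicyclohexyl-1,3,2-dioxaborolane
Conditions: 2, NaH, THF, 0 °C; then 5, THF–DMSO, rt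
Reagents that add atoms: none
Why: The sodium phenoxide of 2 displaces bromide from the carbon next to boron (boron-assisted nucleophilic substitution of a halomethyl boronic ester, well established for aryl oxides); the diol ester and the MOM ether are inert.

Step 4
Reactants: 6 aryloxymethyl boronate
Product: 8 (4S,5S)-2-[(1R)-1-chloro-2-(BiAr-oxy)ethyl]-4,5-dicyclohexyl-1,3,2-dioxaborolane, via lithium dichloromethyl borate 7 (not isolated)
Conditions: CH2Cl2, n-BuLi, THF, −100 °C; then 6; ZnCl2 (2 equiv), −100 °C → rt
Reagents that add atoms: dichloromethyllithium (made in the flask from CH2Cl2 and n-BuLi), [Li]C(Cl)Cl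
Why: Matteson homologation: preformed LiCHCl2 adds to boron to give borate 7, and on warming with ZnCl2 the CH2OAr group shifts from boron to carbon while one chloride leaves. The (S,S)-diol decides which diastereotopic chloride is lost and is expected to give the (R)-chloride (ranking Cl > C9 > B), the future C3. LiCHCl2 is made before 6 is added so that no alkyllithium meets the allylic C–H bonds.

Step 5
Reactants: 9 obovatol
Product: 10 O1-MOM obovatol (4-allyl-2-(4-allylphenoxy)-6-(methoxymethoxy)phenol)
Conditions: MOMCl (1.0 equiv), iPr2NEt, CH2Cl2, −20 → 0 °C
Reagents that add atoms: chloromethyl methyl ether (MOMCl), COCCl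
Why: Mono-alkylation of the catechol at O1, the oxygen with only one ortho substituent and, being meta to the aryloxy group, expected to be slightly the more acidic; O4–H, flanked by two oxygens, stays free. The O4 isomer is expected as a separable minor product, and the assignment would be checked by NOE from OCH2O to the ring A proton next to O1.

Step 6
Reactants: 8 (R)-α-chloro boronate; 10 O1-MOM obovatol
Product: 11 (4S,5S)-2-[(1S)-1-(ArA-oxy)-2-(BiAr-oxy)ethyl]-4,5-dicyclohexyl-1,3,2-dioxaborolane
Conditions: 10, NaH, THF, 0 °C; then 8, THF–DMSO, 0 °C → rt
Reagents that add atoms: none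
Why: Substitution of the α-chloride of a boronic ester by an oxygen nucleophile (Matteson-type displacement): the phenoxide of 10 enters opposite to chloride, through the boron-bound aryloxide or directly, so C3 is inverted to S (ranking O > C9 > B), the arrangement needed in 23. O1 is already capped, so only O4 can react and no free catechol can bind boron.

Step 7
Reactants: 12 5-bromobenzene-1,2,3-triol
Product: 13 6-bromo-2,2-dimethyl-1,3-benzodioxol-4-ol
Conditions: Me2C(OMe)2, TsOH·H2O (cat.), toluene, reflux with removal of MeOH
Reagents that add atoms: 2,2-dimethoxypropane, COC(C)(C)OC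
Why: Acid-catalysed ketal exchange; because 12 is symmetric, either adjacent pair of hydroxyls gives the same mono-ketal and one outer hydroxyl is left free.

Step 8
Reactants: 13 bromophenol ketal; 14 (4-allylphenyl)boronic acid
Product: 15 4-(4-allylphenoxy)-6-bromo-2,2-dimethyl-1,3-benzodioxole
Conditions: Cu(OAc)2 (20 mol %), pyridine, 4 Å MS, CH2Cl2, O2 (1 atm), rt
Reagents that add atoms: none
Why: Chan–Lam coupling (copper-catalysed oxidative O-arylation of a phenol by an arylboronic acid) at room temperature; the aryl bromide and the allyl group are not touched under these conditions.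

Step 9
Reactants: 15 ring C bromide
Product: 16 ArC-magnesium bromide (THF solution, titrated and used directly)
Conditions: Mg turnings, LiCl, THF, 25–40 °C
Reagents that add atoms: magnesium, [Mg]
Why: Direct insertion of magnesium into the aryl C–Br bond, assisted by LiCl; the ketal, the diaryl ether and the allyl group are compatible with an arylmagnesium halide at this temperature.

Step 10
Reactants: 11 (S)-α-aryloxy boronate; 16 ArC-magnesium bromide
Product: 20 (4S,5S)-2-[(1R,2S)-1-ArC-2-(ArA-oxy)-3-(BiAr-oxy)propyl]-4,5-dicyclohexyl-1,3,2-dioxaborolane, via dichloromethyl borate 17 (not isolated), via alpha-chloro boronate 18 (not isolated), via aryl borate 19 (not isolated)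
Conditions: CH2Cl2, n-BuLi, THF, −100 °C; then 11; ZnCl2 (3 equiv), −100 °C → rt; pentane, filtration of Li and Zn salts under argon; then 16, THF, −78 °C → rt
Reagents that add atoms: dichloromethyllithium (made in the flask from CH2Cl2 and n-BuLi), [Li]C(Cl)Cl
Why: LiCHCl2 adds to the trigonal boron of 11 to give borate 17; on warming with ZnCl2 the C3 carbon migrates from boron to the dichloromethyl carbon with retention while one chloride leaves, giving 18 and forming the C2–C3 bond. The closest known reaction is the Matteson homologation of α-alkoxy boronic esters of C2-symmetric diols followed by Grignard substitution of the α-chloride. The leaving chloride is chosen by the (S,S)-diol in the zinc-bridged transition state (reagent control, same sense as in step 4), which is expected to give the (R)-chloride at C2 whatever the configuration at C3. Grignard reagent 16 then adds to boron to give 19, and the ring C aryl group shifts from boron to C2 anti to the departing chloride, forming the C2–aryl bond with inversion; C2 ends as R with boron in the place of the future O1, and C3 keeps the arrangement of 23. No ring is closed. The step needs chloride and not an aryloxide to leave, and a 1,2-shift and not β-elimination of the aryloxy group on C9 (in 17) or on C3 (in 19): metal-activated chloride on the boron-bound carbon is by far the better nucleofuge, both borates are formed at −100 or −78 °C, and the Li and Zn salts are filtered off before 16 is added so that no extra Lewis acid pulls on the C3 aryloxide. The MOM ethers and the ketal are inert to both organometallic reagents, and LiCHCl2 is preformed so that no free butyllithium meets the allylic C–H bonds.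

Step 11
Reactants: 20 benzylic boronate
Product: 21 (1R,2R)-1-ArC-2-(ArA-oxy)-3-(BiAr-oxy)propan-1-ol
Conditions: NaBO3·4H2O, THF–H2O (1:1), rt
Reagents that add atoms: sodium perborate (NaBO3, used as the tetrahydrate), [Na+].[O-]OB=O
Why: Perborate oxidation of a secondary boronic ester: the peroxide adduct on boron rearranges with migration of C2 from boron to oxygen with retention, so the carbinol is R at C2. The mild, weakly basic reagent leaves the five alkenes, the MOM ethers and the ketal alone.

Step 12
Reactants: 21 carbinol
Product: 23 target (2R,3R)-7-allyl-5-(4-allylphenoxy)-2-[3-(4-allylphenoxy)-4,5-dihydroxyphenyl]-3-{[(5,5'-diallyl-2'-hydroxybiphenyl-2-yl)oxy]methyl}-2,3-dihydro-1,4-benzodioxine, via acetonide-protected benzodioxane 22 (not isolated)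
Conditions: CF3CO2H–H2O (9:1), CH2Cl2, 0 °C → rt, argon
Reagents that add atoms: none
Why: Aqueous CF3CO2H hydrolyses both MOM acetals and ionises the benzylic carbinol to a C2 cation stabilised by the para oxygen of ring C. O1 captures it in a six-membered transition state with the ring C aryl group and the C3 side chain both equatorial, so the fixed C3 centre sets C2 as R (trans) in 22 (acid-mediated SN1 etherification). The catechol ketal of 22 is expected to hydrolyse last, giving 23.

## Compound list

1 | magnolol | C=CCc1ccc(O)c(-c2cc(CC=C)ccc2O)c1 | starting material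
2 | mono-MOM magnolol, 5,5'-diallyl-2'-(methoxymethoxy)biphenyl-2-ol | C=CCc1ccc(O)c(-c2cc(CC=C)ccc2OCOC)c1 | intermediate
3 | (S,S)-1,2-dicyclohexylethane-1,2-diol | O[C@@H](C1CCCCC1)[C@@H](O)C1CCCCC1 | starting material
4 | diisopropyl (bromomethyl)boronate | BrCB(OC(C)C)OC(C)C | starting material
5 | (4S,5S)-2-(bromomethyl)-4,5-dicyclohexyl-1,3,2-dioxaborolane | BrCB1O[C@@H](C2CCCCC2)[C@H](C2CCCCC2)O1 | intermediate
6 | (4S,5S)-2-[(BiAr-oxy)methyl]-4,5-dicyclohexyl-1,3,2-dioxaborolane | COCOc1ccc(CC=C)cc1-c1cc(CC=C)ccc1OCB1O[C@@H](C2CCCCC2)[C@H](C2CCCCC2)O1 | intermediate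
7 | lithium dichloromethyl borate from 6 | [Li+].COCOc1ccc(CC=C)cc1-c1cc(CC=C)ccc1OC[B-]1(C(Cl)Cl)O[C@@H](C2CCCCC2)[C@H](C2CCCCC2)O1 | intermediate (not isolated)
8 | (4S,5S)-2-[(1R)-1-chloro-2-(BiAr-oxy)ethyl]-4,5-dicyclohexyl-1,3,2-dioxaborolane | COCOc1ccc(CC=C)cc1-c1cc(CC=C)ccc1OC[C@H](Cl)B1O[C@@H](C2CCCCC2)[C@H](C2CCCCC2)O1 | intermediate
9 | obovatol | C=CCc1cc(O)c(O)c(Oc2ccc(CC=C)cc2)c1 | starting material
10 | O1-MOM obovatol, 4-allyl-2-(4-allylphenoxy)-6-(methoxymethoxy)phenol | C=CCc1cc(OCOC)c(O)c(Oc2ccc(CC=C)cc2)c1 | intermediate
11 | (4S,5S)-2-[(1S)-1-(ArA-oxy)-2-(BiAr-oxy)ethyl]-4,5-dicyclohexyl-1,3,2-dioxaborolane (key-step precursor) | COCOc1ccc(CC=C)cc1-c1cc(CC=C)ccc1OC[C@@H](Oc1c(OCOC)cc(CC=C)cc1Oc1ccc(CC=C)cc1)B1O[C@@H](C2CCCCC2)[C@H](C2CCCCC2)O1 | intermediate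
12 | 5-bromobenzene-1,2,3-triol | Oc1cc(Br)cc(O)c1O | starting material
13 | 6-bromo-2,2-dimethyl-1,3-benzodioxol-4-ol | CC1(C)Oc2cc(Br)cc(O)c2O1 | intermediate
14 | (4-allylphenyl)boronic acid | C=CCc1ccc(B(O)O)cc1 | starting material
15 | 4-(4-allylphenoxy)-6-bromo-2,2-dimethyl-1,3-benzodioxole | C=CCc1ccc(Oc2cc(Br)cc3OC(C)(C)Oc23)cc1 | intermediate
16 | ArC-magnesium bromide | C=CCc1ccc(Oc2cc([Mg]Br)cc3OC(C)(C)Oc23)cc1 | intermediate
17 | lithium dichloromethyl borate from 11 | [Li+].COCOc1ccc(CC=C)cc1-c1cc(CC=C)ccc1OC[C@@H](Oc1c(OCOC)cc(CC=C)cc1Oc1ccc(CC=C)cc1)[B-]1(C(Cl)Cl)O[C@@H](C2CCCCC2)[C@H](C2CCCCC2)O1 | intermediate (not isolated)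
18 | (4S,5S)-2-[(1R,2R)-1-chloro-2-(ArA-oxy)-3-(BiAr-oxy)propyl]-4,5-dicyclohexyl-1,3,2-dioxaborolane | COCOc1ccc(CC=C)cc1-c1cc(CC=C)ccc1OC[C@@H](Oc1c(OCOC)cc(CC=C)cc1Oc1ccc(CC=C)cc1)[C@H](Cl)B1O[C@@H](C2CCCCC2)[C@H](C2CCCCC2)O1 | intermediate (not isolated)
19 | bromomagnesium aryl borate from 18 and 16 | COCOc1ccc(CC=C)cc1-c1cc(CC=C)ccc1OC[C@@H](Oc1c(OCOC)cc(CC=C)cc1Oc1ccc(CC=C)cc1)[C@H](Cl)[B-]1(c2cc(Oc3ccc(CC=C)cc3)c3OC(C)(C)Oc3c2)O[C@@H](C2CCCCC2)[C@H](C2CCCCC2)O1.Br[Mg+] | intermediate (not isolated)
20 | (4S,5S)-2-[(1R,2S)-1-ArC-2-(ArA-oxy)-3-(BiAr-oxy)propyl]-4,5-dicyclohexyl-1,3,2-dioxaborolane (key-step product) | C=CCc1ccc(Oc2cc([C@@H](B3O[C@@H](C4CCCCC4)[C@H](C4CCCCC4)O3)[C@H](Oc3c(OCOC)cc(CC=C)cc3Oc3ccc(CC=C)cc3)COc3ccc(CC=C)cc3-c3cc(CC=C)ccc3OCOC)cc3OC(C)(C)Oc23)cc1 | intermediate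
21 | (1R,2R)-1-ArC-2-(ArA-oxy)-3-(BiAr-oxy)propan-1-ol | C=CCc1ccc(Oc2cc([C@@H](O)[C@H](Oc3c(OCOC)cc(CC=C)cc3Oc3ccc(CC=C)cc3)COc3ccc(CC=C)cc3-c3cc(CC=C)ccc3OCOC)cc3OC(C)(C)Oc23)cc1 | intermediate
22 | (2R,3R)-benzodioxane, 23 with the ring C catechol as acetonide | C=CCc1ccc(Oc2cc([C@H]3Oc4cc(CC=C)cc(Oc5ccc(CC=C)cc5)c4O[C@@H]3COc3ccc(CC=C)cc3-c3cc(CC=C)ccc3O)cc3OC(C)(C)Oc23)cc1 | intermediate (not isolated)
23 | CNP0231734.1, (2R,3R)-7-allyl-5-(4-allylphenoxy)-2-[3-(4-allylphenoxy)-4,5-dihydroxyphenyl]-3-{[(5,5'-diallyl-2'-hydroxybiphenyl-2-yl)oxy]methyl}-2,3-dihydro-1,4-benzodioxine | C=CCc1ccc(Oc2cc([C@H]3Oc4cc(CC=C)cc(Oc5ccc(CC=C)cc5)c4O[C@@H]3COc3ccc(CC=C)cc3-c3cc(CC=C)ccc3O)cc(O)c2O)cc1 | target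

## Step count and least certain steps

Total: 12 steps. Longest linear sequence: 7 steps (1 → 2 → 6 → 8 → 11 → 20 → 21 → 23; the branch starting from 3 is equally long).

**Key step (step 10).** The most likely failure is in the aryl transfer. The bulky, electron-rich Grignard reagent may add slowly to the hindered boron of 18; in that time the chloride can epimerise by halide exchange, and the four-coordinate boron can expel the C3 aryloxide by β-elimination. The fallback sets out from 18 and returns at 21. It replaces the 1,2-shift by a carbonyl addition. Crude 18 is oxidised with NaBO3·4H2O (THF–H2O, 0 °C), which turns the α-chloro boronate into (2R)-2-(ArA-oxy)-3-(BiAr-oxy)propanal F1 by loss of HCl from the chlorohydrin. Crude F1 is added at −78 °C to 16 in THF to give 21 together with its C2 epimer, the (1S,2R)-carbinol F2. Both are taken through step 12 without separation, since they share the C2 cation whose closure is steered by C3. If the carbon insertion itself is at fault, the boron-free sequence described for step 6 reaches 21 as well.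

**Step 6.** The likely failure is slow substitution by the 2,6-disubstituted phenoxide at a secondary, boron-bearing carbon. That would allow chloride-induced epimerisation of 8 and β-elimination of the biaryl oxide from the borate. The fallback sets out from 10 (with 16 and 2) and returns at 21. It forms the C3–O4 bond on a primary α-halo imide and builds the chain by an Evans aldol reaction.
- 10 is alkylated with purchased (S)-4-benzyl-3-(chloroacetyl)oxazolidin-2-one (K2CO3, NaI cat., acetone) to give the aryloxyacetyl imide F3.
- 16 is formylated with DMF to give ring C aldehyde F4.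
- The dibutylboron enolate of F3 (Bu2BOTf, iPr2NEt, CH2Cl2, −78 °C) is added to F4. This should give the syn aldol adduct F5, whose two centres have the arrangement of 21 when the (S)-benzyl auxiliary is used.
- LiBH4 (THF–MeOH, 0 °C) releases the (1R,2R)-diol F6.
- Mitsunobu etherification of the primary hydroxyl of F6 with 2 (PPh3, DIAD, THF, 0 °C) gives 21.

**Step 5.** The likely failure is poor discrimination between O1 and O4, two phenols of similar acidity. The fallback sets out from 9 and returns at 10. It protects both oxygens and then removes one. Exhaustive etherification (MOMCl, NaH, DMF) gives bis-MOM obovatol F7. Controlled methanolysis (dilute HCl in MeOH, 0 °C, stopped at mono-cleavage) is expected to remove first the O4 acetal, which is flanked on both sides and twisted out of the ring plane, leaving 10.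

**Step 12.** The likely failure is incomplete trans selectivity in the kinetic cation closure. The slow ketal hydrolysis also prolongs the acid exposure during which released formaldehyde or the C2 cation can alkylate the electron-rich rings. The fallback sets out from 21, taken through the acid step to a mixture of 23 and its cis isomer, the (2S,3R)-benzodioxane F8, and returns at 23. The acid treatment is kept short and cold. The crude mixture is then equilibrated under argon with K2CO3 in MeOH at rt: the para-phenoxide of ring C opens the C2–O1 bond to a quinone methide, and re-addition of the O1 phenoxide should funnel F8 into the more stable trans isomer 23.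

## Further compounds

F1 | step 10 | (2R)-2-(ArA-oxy)-3-(BiAr-oxy)propanal | COCOc1ccc(CC=C)cc1-c1cc(CC=C)ccc1OC[C@@H](Oc1c(OCOC)cc(CC=C)cc1Oc1ccc(CC=C)cc1)C=O
F2 | step 10 | (1S,2R)-1-ArC-2-(ArA-oxy)-3-(BiAr-oxy)propan-1-ol, C2 epimer of 21 | C=CCc1ccc(Oc2cc([C@H](O)[C@H](Oc3c(OCOC)cc(CC=C)cc3Oc3ccc(CC=C)cc3)COc3ccc(CC=C)cc3-c3cc(CC=C)ccc3OCOC)cc3OC(C)(C)Oc23)cc1
F3 | step 6 | (4S)-4-benzyl-3-[(ArA-oxy)acetyl]oxazolidin-2-one | C=CCc1cc(OCOC)c(OCC(=O)N2[C@@H](Cc3ccccc3)COC2=O)c(Oc2ccc(CC=C)cc2)c1
F4 | step 6 | 7-(4-allylphenoxy)-2,2-dimethyl-1,3-benzodioxole-5-carbaldehyde | C=CCc1ccc(Oc2cc(C=O)cc3OC(C)(C)Oc23)cc1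
F5 | step 6 | (4S)-4-benzyl-3-[(2S,3R)-3-ArC-3-hydroxy-2-(ArA-oxy)propanoyl]oxazolidin-2-one | C=CCc1ccc(Oc2cc([C@@H](O)[C@H](Oc3c(OCOC)cc(CC=C)cc3Oc3ccc(CC=C)cc3)C(=O)N3[C@@H](Cc4ccccc4)COC3=O)cc3OC(C)(C)Oc23)cc1
F6 | step 6 | (1R,2R)-1-ArC-2-(ArA-oxy)propane-1,3-diol | C=CCc1ccc(Oc2cc([C@@H](O)[C@H](Oc3c(OCOC)cc(CC=C)cc3Oc3ccc(CC=C)cc3)CO)cc3OC(C)(C)Oc23)cc1
F7 | step 5 | bis-MOM obovatol, 5-allyl-1,2-bis(methoxymethoxy)-3-(4-allylphenoxy)benzene | C=CCc1cc(OCOC)c(OCOC)c(Oc2ccc(CC=C)cc2)c1
F8 | step 12 | (2S,3R) cis isomer of 23 | C=CCc1ccc(Oc2cc([C@@H]3Oc4cc(CC=C)cc(Oc5ccc(CC=C)cc5)c4O[C@@H]3COc3ccc(CC=C)cc3-c3cc(CC=C)ccc3O)cc(O)c2O)cc1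
A1 | alternative 1 | 6-allyl-4-(4-allylphenoxy)-2-[3-(4-allylphenoxy)-4,5-bis(tert-butyldimethylsilyloxy)phenyl]-1,3-benzodioxole (acetal carbon not defined) | C=CCc1ccc(Oc2cc(C3Oc4cc(CC=C)cc(Oc5ccc(CC=C)cc5)c4O3)cc(O[Si](C)(C)C(C)(C)C)c2O[Si](C)(C)C(C)(C)C)cc1
A2 | alternative 1 | ethyl diazoacetate | CCOC(=O)C=[N+]=[N-]
A3 | alternative 1 | ethyl trans-(2R,3S)-benzodioxane-3-carboxylate, ring C as bis-TBS ether | C=CCc1ccc(Oc2cc([C@H]3Oc4cc(CC=C)cc(Oc5ccc(CC=C)cc5)c4O[C@@H]3C(=O)OCC)cc(O[Si](C)(C)C(C)(C)C)c2O[Si](C)(C)C(C)(C)C)cc1
A4 | alternative 2 | obovatol ortho-quinone, 5-allyl-3-(4-allylphenoxy)cyclohexa-3,5-diene-1,2-dione | C=CCC1=CC(=O)C(=O)C(Oc2ccc(CC=C)cc2)=C1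
A5 | alternative 2 | (E)-cinnamyl biaryl ether of ring C, all phenols as MOM ethers | C=CCc1ccc(Oc2cc(/C=C/COc3ccc(CC=C)cc3-c3cc(CC=C)ccc3OCOC)cc(OCOC)c2OCOC)cc1
A6 | alternative 2 | (2R,3R) tris-MOM ether of 23 | C=CCc1ccc(Oc2cc([C@H]3Oc4cc(CC=C)cc(Oc5ccc(CC=C)cc5)c4O[C@@H]3COc3ccc(CC=C)cc3-c3cc(CC=C)ccc3OCOC)cc(OCOC)c2OCOC)cc1
A7 | alternative 3 | (1R,2S)-1-ArC-1-[5-allyl-3-(4-allylphenoxy)-2-hydroxyphenoxy]-2-hydroxy-3-(tosyloxy)propane | C=CCc1ccc(Oc2cc([C@@H](Oc3cc(CC=C)cc(Oc4ccc(CC=C)cc4)c3O)[C@@H](O)COS(=O)(=O)c3ccc(C)cc3)cc3OC(C)(C)Oc23)cc1
A8 | alternative 3 | terminal epoxide from A7, (R) at C2 and (S) at the oxirane carbon C3 | C=CCc1ccc(Oc2cc([C@@H](Oc3cc(CC=C)cc(Oc4ccc(CC=C)cc4)c3O)[C@@H]3CO3)cc3OC(C)(C)Oc23)cc1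
A9 | alternative 3 | (2R,3R)-benzodioxane-3-methanol, ring C as acetonide | C=CCc1ccc(Oc2cc([C@H]3Oc4cc(CC=C)cc(Oc5ccc(CC=C)cc5)c4O[C@@H]3CO)cc3OC(C)(C)Oc23)cc1
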